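At the time of reading, 15 h, each flask is judged by how much of its charge has become side product.

| flask | substrate | partner | temperature | remark | time |
|---|---|---|---|---|---|
| theta | 20 mM | 30 mM | 10 °C | run made earlier |  |
| beta | 10 mM | 30 mM | 25 °C | run made earlier |  |
| alpha | 15 mM | 30 mM | 10 °C | run made earlier |  |
| delta | 20 mM | 45 mM | 25 °C | run made earlier |  |
| green | 20 mM (in portions, 4, over 6.0 h) | 30.0 mM | 25 °C | first portion at the start, last at 6.0 h | 15 h |
| teal | 20 mM | 30.0 mM | 25 °C | everything together at the start | 15 h |
| blue | 20 mM | 30.0 mM (fed, over 6.0 h) |  | the addition at −15 °C, then warmed to 25 °C; the feed brings no volume worth counting | 15 h |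
| ochre | 20 mM | 30.0 mM (fed, over 6.0 h) | 25 °C | all else is in the flask from the start; the feed brings no volume worth counting | 15 h |
| grey | 20 mM | 30.0 mM |  | everything together at the start at −15 °C, warmed to 25 °C at 6.0 h | 15 h |
| red | 20 mM (fed, over 6.0 h) | 30.0 mM | 25 °C | all else is in the flask from the start; the feed brings no volume worth counting | 15 h |

- theta (time / h: side product / %, target / %, substrate / %): 1.33: 15.1, 0.8, 48.6; 3.00: 34.0, 0.7, 22.0; 8.00: 54.7, 2.7, 8.2; 20.0: 69.4, 9.6, 4.3
- beta (time / h: side product / %, target / %, substrate / %): 1.50: 25.9, 2.0, 25.4; 4.00: 45.5, 10.9, 16.3; 8.00: 55.9, 23.2, 8.2; 12.0: 58.1, 31.2, 4.0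
- alpha (time / h: side product / %, target / %, substrate / %): 3.00: 27.6, 1.1, 24.3; 8.00: 48.1, 2.8, 9.1; 15.0: 58.6, 8.0, 6.9; 25.0: 65.6, 14.3, 4.2
- delta (time / h: side product / %, target / %, substrate / %): 1.50: 40.9, 2.6, 20.1; 4.00: 61.0, 11.0, 9.6; 8.00: 68.4, 21.6, 4.3; 12.0: 68.9, 27.8, 1.8

(standard deviation of a reading: 0.5 percentage points)

* the flask with the highest amount of side product, in percent of the substrate charged ("all alike" if they lie within 1.5 percentage points) (green / teal / blue / ochre / grey / red / all alike)
* final side product, as a percentage of the substrate charged, in green
* final side product, as a percentage of the substrate charged, in teal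
* final side product, as a percentage of the substrate charged, in blue
* final side product, as a percentage of the substrate charged, in ochre
* final side product, as a percentage of the substrate charged, in grey
* final side product, as a percentage of the substrate charged, in red

- percentages count the substrate that a species holds: one side product counts as two
- what was read earlier has a scatter of 0.5 percentage points, one standard deviation

How does the free charge behave? Call the pool whatever is in neither side product nor target. Within it, substrate stands to the unread part at 0.544 in beta at 1.50 h and 0.597 at 12.0 h. The ratio is nearly constant, so it can be frozen, and a side product built from two units then forms as the square of the pool (second-order decay).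

How fast is that? Define the pairing time as the time in which a pool of the whole charge would halve with no target forming. Between the first two readings, with pools 11.3 mM and 5.60 mM, delta gives 1.97 h. Beta, scaled to the same charge from pools 7.21 mM and 4.36 mM, gives 2.00 h. So the pairing time is 1.99 h, with partner differing between the runs.

What does that allow? With no target, the paired share at time t is t/(t+pairing time), a ceiling of 88.3 % at 15 h. Target starts late: delta holds 2.6 % against 40.9 % of side product at 1.50 h. So ochre, with its partner still arriving, should have paired about 75.1 % by the end of its feed and finish between that and the ceiling, above teal. Red's steady substrate feed should bring its pool up towards the level at which pairing matches the feed, 57.5 % of the charge, where pairing runs at a third of the rate of a pool of the whole charge, and green's portions spread the charge over the same time, so red and green should end lower than teal, whose pool starts at the whole charge.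

The forecast names ochre highest, with 74 % there, 71.5 % in teal, 71 % in blue, 71 % in grey, 67 % in green and 66 % in red, holding that “Feeding partner only delays target”.

The flasks give 79.7 % in ochre, 73.0 % in teal, 71.8 % in blue, 71.7 % in grey, 59.9 % in red and 58.9 % in green.

    substrate ⇌ open intermediate (K = 1.80, k = 0.0525 min⁻¹, Ea = 87.0 kJ mol⁻¹, ΔH = −35.0 kJ mol⁻¹)
    partner → second intermediate (k = 0.00170 min⁻¹, Ea = 87.0 kJ mol⁻¹)
    open intermediate + second intermediate → target (k = 0.232 M⁻¹ min⁻¹, Ea = 50.0 kJ mol⁻¹)
    substrate + open intermediate → side product (k = 0.866 M⁻¹ min⁻¹, Ea = 44.0 kJ mol⁻¹)
    (constants at 25 °C)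

Ochre has nearly come to rest in side product. Its pool at 15 h is 1.80 % of substrate plus 3.09 % of open intermediate, and that pool would take 40.6 h to halve by pairing, longer than the 2.8 h half-life of open intermediate on its way to target. At 150 h side product stands at 80.0 %, while target has moved from 15.4 % to 20.0 %.

The neighbour flask is ochre with 12 mM of partner. Its ceiling stays 88.3 %, and shrinking ochre's gap below the ceiling in proportion to partner gives 84.9 %. The flask gives 83.8 %.

The earlier runs and the new flask are simulated with constants of no real substance, noise included.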